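**Plan**

- Feature: in the oxolane (O1, C2 aryl, C3 carrying C9, C4 carrying the benzylic arm C7', C5 as CH2) the C2–O1–C5 triad is an aryl carbonyl ylide, and C3–C4 with its cis C9/C7' arms is the C=C bond of a 5-aryl-2(5H)-furanone (C9 carbonyl, C7' carbinol).
- Retrosynthesis: cut the C9–O aroyl bond and put an oxygen back on C7'; cut C2–C3 and C4–C5 together as a (3+2) cycloaddition; cut C7'–C(alkyne) of the butenolide.
- Forward: O-benzylvanillin gives both the silyl chloromethyl ether 5 (steps 1–3) and the butenolide 9 (steps 4–5). Step 6 closes the oxolane onto the lactone. The lactone is then reduced open, both hydroxyls are aroylated, and one hydrogenolysis removes the benzyl groups and the C7' oxygen.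
- Stereochemistry: C7' comes from a BINOL-controlled alkynylation. It steers the dipole to the opposite face of the cyclic Z alkene (C3, C4 cis), exo approach sets C2 trans to C9, and C7' itself is erased in step 9.

Key step: step 6

Remark: Ar = 4-(benzyloxy)-3-methoxyphenyl; aldehyde 1 (O-benzylvanillin) is commercial.

Assumption: (R)-BINOL is taken to deliver the propiolate to the Re face of 1 (S at C7'), as for other aryl aldehydes in this Ti/Zn system; the configuration would be checked by Mosher esters and (S)-BINOL used if the sense is opposite.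

**Step 1**
Reactants: 1 4-(benzyloxy)-3-methoxybenzaldehyde
Product: 3 rac-[4-(benzyloxy)-3-methoxyphenyl](dimethylphenylsilyl)methanol, via O-boryl ether 2 (not isolated)
Conditions: PhMe2Si–Bpin (1.2 equiv), (IPr)CuCl (5 mol%), NaOtBu (10 mol%), THF, 0 °C → rt; aq. NH4Cl
Reagents that add atoms: (dimethylphenylsilyl)boronic acid pinacol ester, CC1(C)OB(OC1(C)C)[Si](C)(C)c1ccccc1
Why: Copper-catalysed 1,2-addition of a silyl nucleophile from the Si–B reagent to an aryl aldehyde (Cu–Si insertion of C=O, then σ-bond metathesis to the O-boryl ether) should give the α-silyl carbinol without the Brook rearrangement that accompanies silyllithium additions; the new centre is racemic and is lost later in the ylide.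

**Step 2**
Reactants: 3 rac-[4-(benzyloxy)-3-methoxyphenyl](dimethylphenylsilyl)methanol
Product: 4 rac-{[4-(benzyloxy)-3-methoxyphenyl][(methylsulfanyl)methoxy]methyl}dimethylphenylsilane
Conditions: Me2S (8 equiv), (BzO)2 (4 equiv), MeCN, 0 °C
Reagents that add atoms: dimethyl sulfide, CSC
Why: Pummerer-type methylthiomethylation (the thionium ion from Me2S and benzoyl peroxide is trapped by the alcohol) forms the MTM ether without strong base or strong acid, so neither Brook rearrangement nor benzylic ionisation is invited.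

**Step 3**
Reactants: 4 rac-{[4-(benzyloxy)-3-methoxyphenyl][(methylsulfanyl)methoxy]methyl}dimethylphenylsilane
Product: 5 rac-{[4-(benzyloxy)-3-methoxyphenyl](chloromethoxy)methyl}dimethylphenylsilane
Conditions: SO2Cl2 (1.05 equiv), CH2Cl2, −78 °C; volatiles removed cold, used crude
Reagents that add atoms: sulfuryl chloride, O=S(=O)(Cl)Cl
Why: Chlorinolysis of the O,S-acetal with sulfuryl chloride is the standard route from MTM ethers to chloromethyl ethers of electron-rich benzylic alcohols, and at −78 °C the sulfide should react far faster than the arene or the C–Si bond.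

**Step 4**
Reactants: 1 4-(benzyloxy)-3-methoxybenzaldehyde; 6 methyl propiolate
Product: 7 methyl (S)-4-[4-(benzyloxy)-3-methoxyphenyl]-4-hydroxybut-2-ynoate
Conditions: (R)-BINOL (40 mol%), Et2Zn (4 equiv), 6 (4 equiv), HMPA (2 equiv), CH2Cl2, rt; Ti(OiPr)4 (1 equiv); then 1, rt; aq. NH4Cl
Reagents that add atoms: none
Why: BINOL–titanium-mediated asymmetric addition of the zinc acetylide of methyl propiolate to an aryl aldehyde (asymmetric alkynylation) sets C7' as S by Re-face delivery under control of the (R)-BINOL ligand.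

**Step 5**
Reactants: 7 methyl (S)-4-[4-(benzyloxy)-3-methoxyphenyl]-4-hydroxybut-2-ynoate
Product: 9 (R)-5-[4-(benzyloxy)-3-methoxyphenyl]furan-2(5H)-one, via Z-hydroxy enoate 8 (not isolated)
Conditions: H2 (1 atm), Lindlar Pd, quinoline, EtOAc, rt; filter; PPTS (cat.), PhMe, 40 °C
Reagents that add atoms: none
Why: Lindlar semi-hydrogenation gives the Z-enoate, whose hydroxyl then lactonises onto the ester (intramolecular transesterification) under mild acid and without base; the carbinol centre is untouched and its descriptor changes from S to R only through the CIP priorities.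

**Step 6**
Reactants: 5 rac-{[4-(benzyloxy)-3-methoxyphenyl](chloromethoxy)methyl}dimethylphenylsilane; 9 (R)-5-[4-(benzyloxy)-3-methoxyphenyl]furan-2(5H)-one
Product: 11 (3R,3aS,6R,6aR)-3,6-bis[4-(benzyloxy)-3-methoxyphenyl]tetrahydro-1H,3H-furo[3,4-c]furan-1-one, via carbonyl ylide 10 (not isolated)
Conditions: 9 (1 equiv), 5 (1.8 equiv), spray-dried CsF (2 equiv, in portions), MeCN, 0 °C → rt; filtration through Celite, no basic work-up
Reagents that add atoms: none
Why: Fluoride attacks silicon in 5 and 1,3-elimination of the silyl fluoride and chloride should give the aryl carbonyl ylide 10, which adds to the electron-poor C3=C4 bond of 9 in a concerted suprafacial (3+2) cycloaddition, the known behaviour of non-stabilised carbonyl ylides from silyl chloromethyl ethers towards acrylate-type alkenes. The oxolane is closed by this intermolecular [π4s+π2s] annulation, C2–C3 and C4–C5 forming in one event, so the cyclic Z alkene passes on its geometry as the cis ring fusion (C9 and C7' arms cis). Regiochemistry follows from the polarisation of the ylide: the electron-rich aryl group carries the oxocarbenium character, the larger HOMO coefficient sits on CH2 (C5), which bonds to the β-carbon C4, and C2 bonds to the α-carbon C3. The configuration at C3 and C4 is controlled by the C7' aryl group of 9, the dipole approaching the face anti to it as in other additions to 5-substituted furanones; C2 is controlled by exo approach of the aryl-out (W-shaped) ylide, which keeps the aryl group away from the lactone carbonyl and gives the 2,3-trans adduct, a minor C2 epimer being removed by chromatography. The step needs the C7' configuration of 9 to survive although its γ-hydrogen is acidic; sparingly soluble CsF, low temperature, an excess of the more fluorophilic silane 5 and a base-free work-up are chosen to secure this.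

**Step 7**
Reactants: 11 (3R,3aS,6R,6aR)-3,6-bis[4-(benzyloxy)-3-methoxyphenyl]tetrahydro-1H,3H-furo[3,4-c]furan-1-one
Product: 12 (R)-[4-(benzyloxy)-3-methoxyphenyl]{(3S,4S,5R)-5-[4-(benzyloxy)-3-methoxyphenyl]-4-(hydroxymethyl)oxolan-3-yl}methanol
Conditions: LiAlH4, THF, 0 °C; Rochelle salt work-up, no acid contact
Reagents that add atoms: none
Why: Hydride reduction of the lactone to the diol frees C9 as a primary alcohol and C7' as a secondary benzylic alcohol, and the ring stereocentres should be safe because reduction of the transient aldehyde outpaces its enolisation.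

**Step 8**
Reactants: 12 (R)-[4-(benzyloxy)-3-methoxyphenyl]{(3S,4S,5R)-5-[4-(benzyloxy)-3-methoxyphenyl]-4-(hydroxymethyl)oxolan-3-yl}methanol; 13 4-(benzyloxy)benzoic acid
Product: 14 C9,C7'-bis[4-(benzyloxy)benzoate] of diol 12
Conditions: 13 (2.5 equiv), EDC·HCl (3 equiv), DMAP (0.5 equiv), CH2Cl2, 0 °C → rt
Reagents that add atoms: none
Why: Steglich esterification acylates both hydroxyls, the C9 ester being the one kept in the target and the C7' ester serving to turn the benzylic oxygen into a leaving group for hydrogenolysis.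

**Step 9**
Reactants: 14 C9,C7'-bis[4-(benzyloxy)benzoate] of diol 12
Product: 15 agastinol, [(2R,3S,4S)-2-(4-hydroxy-3-methoxyphenyl)-4-(4-hydroxy-3-methoxybenzyl)oxolan-3-yl]methyl 4-hydroxybenzoate
Conditions: H2 (1 atm), 10% Pd/C, EtOAc–THF, rt, stopped when the C7' ester is consumed
Reagents that add atoms: none
Why: Palladium-catalysed hydrogenolysis should remove the four O-benzyl groups and the benzylic C7' acyloxy group (which, once the para phenol is free, can also leave by 1,6-elimination to a quinone methide that is hydrogenated at once), while the non-benzylic C9 ester and the cyclic benzylic ether C2–O1 with its poorer leaving group remain; the C7' stereocentre disappears here.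

**Compound list**

1 | 4-(benzyloxy)-3-methoxybenzaldehyde | COc1cc(C=O)ccc1OCc1ccccc1 | starting material
2 | rac-O-(pinacolboryl) ether of 3 | COc1cc(C(OB2OC(C)(C)C(C)(C)O2)[Si](C)(C)c2ccccc2)ccc1OCc1ccccc1 | intermediate
3 | rac-[4-(benzyloxy)-3-methoxyphenyl](dimethylphenylsilyl)methanol | COc1cc(C(O)[Si](C)(C)c2ccccc2)ccc1OCc1ccccc1 | intermediate
4 | rac-{[4-(benzyloxy)-3-methoxyphenyl][(methylsulfanyl)methoxy]methyl}dimethylphenylsilane | COc1cc(C(OCSC)[Si](C)(C)c2ccccc2)ccc1OCc1ccccc1 | intermediate
5 | rac-{[4-(benzyloxy)-3-methoxyphenyl](chloromethoxy)methyl}dimethylphenylsilane | COc1cc(C(OCCl)[Si](C)(C)c2ccccc2)ccc1OCc1ccccc1 | intermediate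
6 | methyl propiolate | C#CC(=O)OC | starting material
7 | methyl (S)-4-[4-(benzyloxy)-3-methoxyphenyl]-4-hydroxybut-2-ynoate | COc1cc([C@H](O)C#CC(=O)OC)ccc1OCc1ccccc1 | intermediate
8 | methyl (R,Z)-4-[4-(benzyloxy)-3-methoxyphenyl]-4-hydroxybut-2-enoate | COc1cc([C@H](O)/C=C\C(=O)OC)ccc1OCc1ccccc1 | intermediate
9 | (R)-5-[4-(benzyloxy)-3-methoxyphenyl]furan-2(5H)-one | COc1cc([C@H]2C=CC(=O)O2)ccc1OCc1ccccc1 | intermediate
10 | carbonyl ylide ArCH(–)–O(+)=CH2 | C=[O+][CH-]c1ccc(OCc2ccccc2)c(OC)c1 | intermediate
11 | (3R,3aS,6R,6aR)-3,6-bis[4-(benzyloxy)-3-methoxyphenyl]tetrahydro-1H,3H-furo[3,4-c]furan-1-one (cis-fused; both aryl groups exo) | COc1cc([C@H]2[C@@H]3CO[C@@H](c4ccc(OCc5ccccc5)c(OC)c4)[C@@H]3C(=O)O2)ccc1OCc1ccccc1 | intermediate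
12 | (R)-[4-(benzyloxy)-3-methoxyphenyl]{(3S,4S,5R)-5-[4-(benzyloxy)-3-methoxyphenyl]-4-(hydroxymethyl)oxolan-3-yl}methanol | COc1cc([C@H](O)[C@@H]2CO[C@@H](c3ccc(OCc4ccccc4)c(OC)c3)[C@@H]2CO)ccc1OCc1ccccc1 | intermediate
13 | 4-(benzyloxy)benzoic acid | O=C(O)c1ccc(OCc2ccccc2)cc1 | starting material
14 | bis-ester: (2R,3S,4S)-oxolane with 2-Ar, 3-CH2O-[4-(benzyloxy)benzoyl], 4-[(R)-CH(Ar)O-(4-(benzyloxy)benzoyl)] | COc1cc([C@H](OC(=O)c2ccc(OCc3ccccc3)cc2)[C@@H]2CO[C@@H](c3ccc(OCc4ccccc4)c(OC)c3)[C@@H]2COC(=O)c2ccc(OCc3ccccc3)cc2)ccc1OCc1ccccc1 | intermediate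
15 | agastinol | COc1cc(C[C@@H]2CO[C@@H](c3ccc(O)c(OC)c3)[C@@H]2COC(=O)c2ccc(O)cc2)ccc1O | target

**Step count**

Total: 9 steps. Longest linear sequence: 7 steps (1 → 3 → 4 → 5 → 11 → 12 → 14 → 15; steps 1, 2, 3, 6, 7, 8, 9).

**Steps most likely to fail**

Step 6. Fluoride, or the basic ylide itself, may deprotonate the acidic γ-position of 9, so that the dipolarophile racemises or tautomerises before it is trapped; regio- and exo/endo control at C2 may also be incomplete. The fallback sets out from 5 and replaces 9 by commercial (5R)-5-(l-menthyloxy)furan-2(5H)-one, whose γ-centre is an acetal rather than a benzylic carbon and which tolerates fluoride and amine catalysis. Its menthyloxy group occupies the position of the aryl group of 9, so the same CsF-induced cycloaddition, again anti to the C5 substituent, should give the menthyloxy cycloadduct F1 with the same C3/C4 configuration as 11. Aqueous trifluoroacetic acid then hydrolyses the acetal to the lactol F2. Excess (4-benzyloxy-3-methoxyphenyl)magnesium bromide, made from the commercial aryl bromide, adds to the open aldehyde–carboxylate form of F2, and mild acidification relactonises the product. This returns to the route at 11, accompanied by its C7' epimer, the 7'-epi-lactone F3. The pair need not be separated: F3 passes through steps 7 and 8 as the 7'-epi-diol F4 and the 7'-epi-bis-ester F5, and step 9 turns F5 into 15 exactly as it does 14, because C7' becomes CH2.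

Step 3. Sulfuryl chloride or the methanesulfenyl chloride it releases may attack the electron-rich ring or the benzylic C–Si bond, or the chloromethyl ether may decompose on concentration. The fallback sets out from 1 and builds the same ylide from the regioisomeric precursor, with silicon on the methylene side and the leaving group on the benzylic carbon. Acid-catalysed acetalisation of 1 with (trimethylsilyl)methanol (PPTS, benzene, Dean–Stark) gives the bis(silylmethyl) acetal F6. Acetyl chloride in CH2Cl2 at 0 °C converts F6 into the α-chlorobenzyl silylmethyl ether F7, the classical acetal-to-α-chloro-ether exchange. F7 is used at once with CsF and 9 in MeCN; ionisation of the benzylic chloride followed by desilylation gives the identical ylide 10, and the route is rejoined at 11.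

Step 9. The cyclic benzylic ether C2–O1 may be hydrogenolysed (ring opening to the seco-lignan) before cleavage of the hindered C7' ester is complete. The fallback sets out from 12 and removes the C7' oxygen by a radical reaction, so that hydrogenation only has to cleave aryl benzyl ethers. One equivalent of 13 (EDC, cat. DMAP, −10 °C) acylates the primary C9 hydroxyl selectively to give the C9 mono-ester F8. Phenyl chlorothionoformate and pyridine convert the C7' hydroxyl into the thionocarbonate F9. Bu3SnH/AIBN in toluene at 80 °C (Barton–McCombie deoxygenation through the benzylic radical) then gives tri-O-benzyl agastinol F10. A brief hydrogenolysis (H2, Pd/C, EtOAc) of the three aryl benzyl ethers, the fastest C–O cleavage in the molecule, returns to the route at 15.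

**Further compounds**

F1 | step 6 | (3R,3aS,6R,6aR)-6-[4-(benzyloxy)-3-methoxyphenyl]-3-[(1R,2S,5R)-menthyloxy]tetrahydro-1H,3H-furo[3,4-c]furan-1-one | CC(C)[C@@H]1CC[C@@H](C)C[C@H]1O[C@H]1[C@@H]2CO[C@@H](c3ccc(OCc4ccccc4)c(OC)c3)[C@@H]2C(=O)O1
F2 | step 6 | (3aS,6R,6aR)-6-[4-(benzyloxy)-3-methoxyphenyl]-3-hydroxytetrahydro-1H,3H-furo[3,4-c]furan-1-one (anomeric mixture) | OC1[C@@H]2CO[C@@H](c3ccc(OCc4ccccc4)c(OC)c3)[C@@H]2C(=O)O1
F3 | step 6 | (3S,3aS,6R,6aR)-3,6-bis[4-(benzyloxy)-3-methoxyphenyl]tetrahydro-1H,3H-furo[3,4-c]furan-1-one (7'-epi-11) | COc1cc([C@@H]2[C@@H]3CO[C@@H](c4ccc(OCc5ccccc5)c(OC)c4)[C@@H]3C(=O)O2)ccc1OCc1ccccc1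
F4 | step 6 | 7'-epi-diol, (S)-carbinol epimer of 12 | COc1cc([C@@H](O)[C@@H]2CO[C@@H](c3ccc(OCc4ccccc4)c(OC)c3)[C@@H]2CO)ccc1OCc1ccccc1
F5 | step 6 | 7'-epi-bis-ester, C7' epimer of 14 | COc1cc([C@@H](OC(=O)c2ccc(OCc3ccccc3)cc2)[C@@H]2CO[C@@H](c3ccc(OCc4ccccc4)c(OC)c3)[C@@H]2COC(=O)c2ccc(OCc3ccccc3)cc2)ccc1OCc1ccccc1
F6 | step 3 | 4-(benzyloxy)-3-methoxybenzaldehyde bis[(trimethylsilyl)methyl] acetal | COc1cc(C(OC[Si](C)(C)C)OC[Si](C)(C)C)ccc1OCc1ccccc1
F7 | step 3 | rac-({[4-(benzyloxy)-3-methoxyphenyl]chloromethoxy}methyl)trimethylsilane | COc1cc(C(Cl)OC[Si](C)(C)C)ccc1OCc1ccccc1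
F8 | step 9 | C9 mono-[4-(benzyloxy)benzoate] of diol 12 | COc1cc([C@H](O)[C@@H]2CO[C@@H](c3ccc(OCc4ccccc4)c(OC)c3)[C@@H]2COC(=O)c2ccc(OCc3ccccc3)cc2)ccc1OCc1ccccc1
F9 | step 9 | C7' O-phenyl thionocarbonate of F8 | COc1cc([C@H](OC(=S)Oc2ccccc2)[C@@H]2CO[C@@H](c3ccc(OCc4ccccc4)c(OC)c3)[C@@H]2COC(=O)c2ccc(OCc3ccccc3)cc2)ccc1OCc1ccccc1
F10 | step 9 | tri-O-benzyl agastinol | COc1cc(C[C@@H]2CO[C@@H](c3ccc(OCc4ccccc4)c(OC)c3)[C@@H]2COC(=O)c2ccc(OCc3ccccc3)cc2)ccc1OCc1ccccc1
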